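The runs were generated by integration with made-up constants; the scatter is artificial.

What does the noon flask hold at 50 min, and which move then gains target?

the same everywhere: starting material 0.33 M; second substrate 0.165 M; free catalyst 0.66 mM
- noon: temperature 0 °C; the very flask that is asked about, followed so far
- spring: temperature 6 °C; run made earlier
- flask: temperature 0 °C; time 50 min

- noon (time / min: target / %): 8.00: 55.4; 15.0: 56.6; 25.0: 57.2; 30.0: 56.9
- spring (time / min: target / %): 8.00: 41.8; 15.0: 41.1; 25.0: 41.5; 30.0: 41.5

(readings scatter by 1 percentage point)

- green: change nothing and wait 1.5 h more
- grey: at 50 min add free catalyst, 100% of the amount charged, then wait 1.5 h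
- red: at 50 min take out 90% of the target then present, then wait 1.5 h
- violet: at 50 min raise the temperature by 25 K, then wait 1.5 h

- target, in percent of the starting material first charged, at 50 min
- what to do for the largest gain in target; "none" if nothing gains more than 2 percentage points (green / grey / red / violet / none)
- target present, with what was taken out counted in, in percent of the starting material first charged, after green
- target present, with what was taken out counted in, in percent of the starting material first charged, after red

- what is taken out of target is counted as made
- additions bring no volume worth counting

I start from the readings, not from a simulation. The noon run is flat within its scatter, with a mean of 56.5%. That stands above the 50.0% a one-to-one use of second substrate permits, so I don't take second substrate as the limiting reagent. The noon flask also stops short of its charge of starting material, with 43.5% unaccounted for as target. I read the stop as lost catalyst, though the readings can't prove that.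

So I divide the rate of making target by the rate of losing catalyst, and time drops out. The plateau times [starting material] over [free catalyst] gives 283. This is the budget, the target made per catalyst charged before the flask stops, also called the turnover number.

On this reading, waiting and removing target add nothing at noon. At an unchanged budget, grey's second charge would buy 56.5% of the starting material, against the 43.5% not turned into target. But I read that budget from the full charge, and at 50 min the noon flask has less starting material to offer, so I don't assume the budget holds for grey. I claim no more than a cap on the gain, 43 percentage points.

Is one number enough? The spring run gives 207 at 6 °C, lower than noon. So the budget holds for one temperature, and I use it at 0 °C.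

The forecast gives 57% (56% to 58%), 57% after green, 57% after red, and chooses grey. Its ground is: “Fresh catalyst restarts the reaction”. It expects 75 to 80% after grey, where my cap reaches 100%.

    starting material + free catalyst ⇌ catalyst intermediate A (K = 3.50 L mol⁻¹, k = 350 L mol⁻¹ s⁻¹, Ea = 36.0 kJ mol⁻¹, ΔH = −29.0 kJ mol⁻¹)
    catalyst intermediate A → free catalyst + target (k = 18.0 s⁻¹, Ea = 49.0 kJ mol⁻¹)
    second substrate + free catalyst ⇌ catalyst intermediate B (K = 3.20 L mol⁻¹, k = 120 L mol⁻¹ s⁻¹, Ea = 40.0 kJ mol⁻¹, ΔH = −1.00 kJ mol⁻¹)
    catalyst intermediate B → free catalyst + second product (k = 20.0 s⁻¹, Ea = 50.0 kJ mol⁻¹)
    catalyst intermediate B → spent catalyst (k = 0.170 s⁻¹, Ea = 64.0 kJ mol⁻¹)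
    (constants at 0 °C)

The flask gives 55.9%, and 55.9% after green and 55.9% after red. Green, red and violet gain 0 points, while grey gains 42 points, against my cap of 43 points. A neighbour flask with 0.0026 M of free catalyst has a budget covering 2.23 times its starting material, and it reaches 100% target. The noon flask is at rest: at 50.0 min spent catalyst stands at 100% and free catalyst at 0%. Ten times the time moves nothing: at 500 min starting material stands at 44.1% and target at 55.9%.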